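The numbers of this flask are assumed, and the outcome is calculated.

I took the easy step first: 0.0012 mol% on 0.10 M of starting material put 1.20 × 10⁻⁶ M of free enzyme into each flask.

    free enzyme → unfolded enzyme (k1 = 8.6 × 10⁻⁵ s⁻¹, Ea1 = 201 kJ mol⁻¹)
    starting material + free enzyme ⇌ first complex (K2 = 2.3 M⁻¹, k2 = 24000 M⁻¹ s⁻¹, Ea2 = 17.0 kJ mol⁻¹, ΔH2 = 12.0 kJ mol⁻¹)
    first complex → loaded enzyme + first product (k3 = 640 s⁻¹, Ea3 = 50.0 kJ mol⁻¹)
    second substrate + loaded enzyme ⇌ second complex (K4 = 330 M⁻¹, k4 = 48000 M⁻¹ s⁻¹, Ea4 = 23.0 kJ mol⁻¹, ΔH4 = −79.0 kJ mol⁻¹)
    second complex → free enzyme + target (k5 = 4800 s⁻¹, Ea5 = 53.0 kJ mol⁻¹)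
    free enzyme → spent catalyst (k6 = 0.0081 s⁻¹, Ea6 = 82.0 kJ mol⁻¹)
    (constants at 20 °C)

- alpha: starting material 0.10 M; second substrate 1.50 equiv; free enzyme 0.0012 mol%; temperature 20 °C; time 15 min
- beta: starting material 0.10 M; second substrate 1.50 equiv; free enzyme 0.0012 mol%; temperature 40 °C; time 15 min

- the list of constants is for 20 °C, to be carried to other temperatures by the activation energies and enthalpies

- which flask leads in amount of target, in percent of the starting material charged ("all alike" within 1.5 percentage points) (alpha / beta / all alike)
- how much target is there at the end, in percent of the starting material charged: alpha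
- how much target is there at the end, in percent of the starting material charged: beta

**The clock.** Free enzyme is lost by unfolding and by turning into spent catalyst. In alpha these sum to a death constant of 0.00819 s⁻¹, so the free form lasts 122 s on average, less than the 15 min allowed. I therefore stopped counting time and counted turnovers.

**The ratio.** In alpha, loaded enzyme is taken up at above 4800 s⁻¹ and second complex breaks at 4800 s⁻¹, both faster than first complex goes on at 640 s⁻¹. So I took free enzyme as the resting state, with first complex in steady state. In alpha first complex falls back at 10400 s⁻¹, so target forms at a capture constant times [starting material][free enzyme]. That constant is the binding constant scaled by the onward share, 1390 M⁻¹ s⁻¹ in alpha. Dividing this rate by the death rate removes time and [free enzyme]. Since [starting material] falls as target rises, integrating gives a yield of one minus exp(−B). Here B, charged [free enzyme] times capture constant over death constant, came to 0.203 in alpha; I called it the turnover budget.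

**Turned round.** Beta could lead on equal charges if warming raised capture more than death. Taking the onward step's factor 3.7 as yardstick and scaling each constant by its energy, beta's capture constant came to 6230 M⁻¹ s⁻¹, up 4.49-fold. Its death constant came to 0.0861 s⁻¹, up 10.5-fold. Beta stood short by a factor of 2.34. Its budget was alpha's cut by that factor, 0.0868, so I committed to 18.4% in alpha and 8.32% in beta, a gap of 10 percentage points, above the margin.

**The forecast.** It named alpha, with 18.3% and 8.3%, holding that “its yield is set by how many turnovers the enzyme makes before dying”. My alpha figure stood 0.100 points above its figure.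

**The run.** Alpha gave 18.4% and beta 8.32%, so alpha led. At 15.0 min alpha held 82% of its starting material beside 0.202% of its free enzyme, and at 150 min its target stood at 18.4%, so alpha had stopped with that material unused. A neighbour of beta was charged with 0.040 M of starting material at the same loading. Its enzyme charge falls in step, so its budget is beta's scaled down to 0.0347, which gives 3.41%. That neighbour gave 3.41%.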